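At a fixed conversion one quantity does not move with the charge: if one reagent goes per substrate, the reagent spent is the same however much was put in.

| setting | Sunday's | flask |
|---|---|---|
| substrate | 0.20 M | 0.20 M |
| reagent | 1.5 equiv | 1.50 equiv |
| free catalyst | 1 mol% | 1 mol% |
| remark | the very flask that is asked about, followed so far |  |

- Sunday's (time / min: target / %, substrate / %): 0.667: 1.7, 97.5; 1.50: 0, 96.9; 4.00: 4.9, 95.2; 10.0: 9.5, 89.6

(each reading ± 1 percentage point)

- apparent order in reagent when 30 % of the substrate are converted (percent change of the rate of making target for one percent more reagent charged)
- factor on the rate of making target when 30 % of the substrate are converted if reagent is charged twice over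

- the numbers in the tables scatter by 1 percentage point (one standard deviation)
- no earlier run changes the charge of reagent; that part of a forecast is a guess

Sunday's readings stand at 9.5 % target after 10.0 min, and the substrate lost matches that within the scatter of 1 percentage point. They hold a single charge of reagent, so any order in reagent is a guess.

Now take logarithms. At 30 % conversion of this flask the reagent left is 80.0 % of its charge, so one percent more charge raises the reagent present by 1.25 percent. Call this ratio of charge to reagent left the lever. At this fixed conversion, the apparent order in the charge is then the lever times n, the order in the reagent present.

Two chemists dispute n. The first holds to one step, first order in reagent, so n is one. By my reckoning on that view, the apparent order equals the lever, and doubling the charge multiplies the rate by 2.25. The second, who made the forecast, expects part of the catalyst to be bound and answers 1 and 1.9, calling this “a chemist's prior”. Through the lever, I read that order as n = 0.800.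

The flask gives 0.71 and 1.46, so the forecast stands nearer than the first chemist, though still high.

    reagent + catalyst intermediate A → catalyst intermediate B (k = 5.20 M⁻¹ min⁻¹)
    catalyst intermediate B → catalyst intermediate C (k = 7.00 min⁻¹)
    substrate + free catalyst → catalyst intermediate A (k = 34.0 M⁻¹ min⁻¹)
    catalyst intermediate C ⇌ free catalyst + target (K = 0.0540 M, k = 170 min⁻¹)
    free catalyst ⇌ dormant form (K = 14.0, k = 0.0390 min⁻¹)

Through the lever, n is 0.566. The first chemist's view has its region in the step of reagent with catalyst intermediate A, the resting state of this flask, which holds 49.9 % of the catalyst at 30.0 min, more than any other form. The passing of free catalyst into dormant form acts on a different order: it takes the apparent order in free catalyst from 1.0 to 1.2. Part of the shortfall comes from free catalyst + target falling back to catalyst intermediate C: the same run without that step has apparent order 0.85, and through the same lever n = 0.680.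

(Readings and results stem from a simulated flask on assumed constants; noise was put on by code.)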